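**Retrosynthetic overview**
1. Ring A is inherited, not built: phloroglucinol 1 and isobutyryl chloride 2 give acylphloroglucinol 3, and dearomatising gem-dimethylation gives trione 4 (first ring event).
2. The tertiary carbinol is taken from the chiral pool: (R)-linalool 5, its vinyl-selective epoxide 6 and, through sulfonium salt 7, the α-chloroketone 8, an enolonium equivalent.
3. Key C–C disconnection (C3–C3a of the target): 1,4-diketone 9 comes from the C6 enolate of 4 and 8, two carbons that are each natively a nucleophilic carbonyl α-carbon.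
4. FGI: the C2 carbinol of diol 10 comes from catalyst-controlled reduction of the side-chain ketone of 9, because the neighbouring stereocentre (methyl versus a primary chain) cannot bias it.
5. C–O disconnection: the dihydrofuran (ring B) of target 11 is closed last, by dehydration of 10.

Assumption: the enolised triones 4, 9, 10 and 11 are each drawn as one tautomer (the enol geometry of 11 is that of the hydrogen-bonded tautomer, not set by a reagent), and commercial (R)-(−)-linalool of at least 95% ee is used as supplied.

**Step 1**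
Reactants: 1 phloroglucinol (benzene-1,3,5-triol); 2 isobutyryl chloride (2-methylpropanoyl chloride)
Product: 3 2-methyl-1-(2,4,6-trihydroxyphenyl)propan-1-one
Conditions: AlCl3 (4 equiv), PhNO2–CH2Cl2, 0 → 45 °C; aq. HCl
Reagents that add atoms: none
Why: Friedel–Crafts acylation of the electron-rich triol; the first acyl group deactivates the ring, so mono-acylation is clean, and no stereocentre is involved.

**Step 2**
Reactants: 3 2-methyl-1-(2,4,6-trihydroxyphenyl)propan-1-one
Product: 4 3,5-dihydroxy-4,4-dimethyl-2-(2-methylpropanoyl)cyclohexa-2,5-dien-1-one (isobutyrylfilicinic acid)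
Conditions: NaOMe (3.5 equiv), MeI (2.2 equiv), MeOH, 0 °C → rt; aq. HCl; chromatography
Reagents that add atoms: iodomethane CI
Why: Dearomative double C-methylation of the phloroglucinol polyanion: the second methyl enters at the carbon already methylated, which dearomatises the ring to the gem-dimethyl trione and leaves C6–H as the only ring carbon nucleophile for step 5; mono- and trimethylated by-products are removed by chromatography.

**Step 3**
Reactants: 5 (R)-(−)-linalool ((3R)-3,7-dimethylocta-1,6-dien-3-ol)
Product: 6 (2R)-6-methyl-2-(oxiran-2-yl)hept-5-en-2-ol (both oxirane epimers)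
Conditions: VO(acac)2 (2 mol %), t-BuOOH (1.3 equiv), CH2Cl2, 0 °C → rt
Reagents that add atoms: tert-butyl hydroperoxide CC(C)(C)OO
Why: Hydroxyl-directed VO(acac)2/t-BuOOH epoxidation: the vanadium alkoxide of the tertiary allylic alcohol delivers oxygen only to the adjacent vinyl group and leaves the more electron-rich but undirected trisubstituted alkene; the carbinol stereocentre comes unchanged from the chiral pool, and the unselectively formed oxirane centre is oxidised away in step 4.

**Step 4**
Reactants: 6 (2R)-6-methyl-2-(oxiran-2-yl)hept-5-en-2-ol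
Product: 8 (3R)-1-chloro-3-hydroxy-3,7-dimethyloct-6-en-2-one, via chloro-alkoxysulfonium chloride 7 (not isolated)
Conditions: (COCl)2 (2.5 equiv), DMSO (5 equiv), CH2Cl2, −78 °C; add 6, MeOH (cat.), −78 → −40 °C; Et3N (6 equiv), → 0 °C
Reagents that add atoms: oxalyl chloride ClC(=O)C(=O)Cl
Why: Swern-type oxidative opening of an epoxide with activated DMSO: chloride opens the sulfonium-activated oxirane by SN2 at the unhindered CH2, and the secondary alkoxysulfonium salt 7 collapses with Et3N to the ketone as in a Swern oxidation, so both epimers of 6 converge on one α-chloroketone while the tertiary hydroxyl (no α-hydrogen) is returned on work-up.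

**Step 5**
Reactants: 4 isobutyrylfilicinic acid; 8 (3R)-1-chloro-3-hydroxy-3,7-dimethyloct-6-en-2-one
Product: 9 3,5-dihydroxy-6-[(3R)-3-hydroxy-3,7-dimethyl-2-oxooct-6-en-1-yl]-4,4-dimethyl-2-(2-methylpropanoyl)cyclohexa-2,5-dien-1-one
Conditions: K2CO3 (2.2 equiv), acetone–H2O (5:1), rt → 40 °C; 1 M HCl to pH 4, 0 °C; used crude (partly as its cyclic hemiketal)
Reagents that add atoms: none
Why: Enolate C-alkylation with an α-haloketone acting as an enolonium equivalent (first stage of a Feist–Bénary furan synthesis): the soft C6 carbanion of the dianion of 4 displaces chloride by SN2 at the carbonyl-activated CH2 of 8, joining two natively nucleophilic α-carbons into the 1,4-dicarbonyl array; the hindered ketone of 8 disfavours the aldol-first pathway, water favours C- over O-alkylation, and the carbinol stereocentre is not touched.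

**Step 6**
Reactants: 9 the 1,4-diketone from step 5
Product: 11 (2S,7Z)-7-(1-hydroxy-2-methylpropylidene)-2-[(2R)-2-hydroxy-6-methylhept-5-en-2-yl]-5,5-dimethyl-2,3-dihydro-1-benzofuran-4,6(5H,7H)-dione (target CNP0317212.1), via side-chain diol 10 (not isolated)
Conditions: catecholborane (4.5 equiv), toluene–CH2Cl2, 0 °C; (R)-Me-CBS ((R)-1-methyl-3,3-diphenyltetrahydro-1H,3H-pyrrolo[1,2-c][1,3,2]oxazaborole, 0.3 equiv), −78 → −40 °C; MeOH; then TsOH·H2O (5 mol %), CH2Cl2, rt
Reagents that add atoms: none
Why: Corey–Bakshi–Shibata reduction followed by acid-catalysed dehydrative cyclisation (enol-ether formation): with all O–H groups capped as catechol borates, the (R)-oxazaborolidine distinguishes the quaternary carbinol side (large) from the CH2 side (small) of the side-chain ketone and sets C2 as S under catalyst control; TsOH then condenses this secondary hydroxyl with the less hindered ring carbonyl next to the acyl-bearing carbon, closing the five-membered ring with retention at C2 because its C–O bond is never broken.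

**Compound list**
1 | phloroglucinol (benzene-1,3,5-triol) | Oc1cc(O)cc(O)c1 | starting material
2 | isobutyryl chloride | CC(C)C(Cl)=O | starting material
3 | 2-methyl-1-(2,4,6-trihydroxyphenyl)propan-1-one | CC(C)C(=O)c1c(O)cc(O)cc1O | intermediate
4 | 3,5-dihydroxy-4,4-dimethyl-2-(2-methylpropanoyl)cyclohexa-2,5-dien-1-one | CC(C)C(=O)C1=C(O)C(C)(C)C(O)=CC1=O | intermediate
5 | (R)-(−)-linalool | CC(C)=CCC[C@@](C)(O)C=C | starting material
6 | (2R)-6-methyl-2-(oxiran-2-yl)hept-5-en-2-ol, both oxirane epimers | CC(C)=CCC[C@@](C)(O)C1CO1 | intermediate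
7 | {[(3R)-1-chloro-3-hydroxy-3,7-dimethyloct-6-en-2-yl]oxy}dimethylsulfonium chloride, both C2 epimers | CC(C)=CCC[C@@](C)(O)C(CCl)O[S+](C)C.[Cl-] | intermediate
8 | (3R)-1-chloro-3-hydroxy-3,7-dimethyloct-6-en-2-one | CC(C)=CCC[C@@](C)(O)C(=O)CCl | intermediate
9 | 3,5-dihydroxy-6-[(3R)-3-hydroxy-3,7-dimethyl-2-oxooct-6-en-1-yl]-4,4-dimethyl-2-(2-methylpropanoyl)cyclohexa-2,5-dien-1-one | CC(C)C(=O)C1=C(O)C(C)(C)C(O)=C(CC(=O)[C@](C)(O)CCC=C(C)C)C1=O | intermediate
10 | 6-[(2S,3R)-2,3-dihydroxy-3,7-dimethyloct-6-en-1-yl]-3,5-dihydroxy-4,4-dimethyl-2-(2-methylpropanoyl)cyclohexa-2,5-dien-1-one | CC(C)C(=O)C1=C(O)C(C)(C)C(O)=C(C[C@H](O)[C@](C)(O)CCC=C(C)C)C1=O | intermediate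
11 | (2S,7Z)-7-(1-hydroxy-2-methylpropylidene)-2-[(2R)-2-hydroxy-6-methylhept-5-en-2-yl]-5,5-dimethyl-2,3-dihydro-1-benzofuran-4,6(5H,7H)-dione | CC(C)=CCC[C@@](C)(O)[C@@H]1CC2=C(O1)/C(=C(/O)C(C)C)C(=O)C(C)(C)C2=O | target

**Totals**
Total step count: 6. Longest linear sequence: 4 steps (steps 3, 4, 5, 6 from 5; equally steps 1, 2, 5, 6 from 1).

**Steps most likely to fail, with fallbacks**

The reduction and ring closure of step 6 carry the most risk. The ketone of 9 may be masked as its hemiketal, the borate-laden substrate may erode catalyst control, and ring closure can also give the regioisomeric enol ether or the six-membered ether through the tertiary hydroxyl. If so, the stereocentre is set before the coupling instead. This fallback sets out from 8. The same (R)-Me-CBS/catecholborane reduction, now on a simple α-chloroketone, gives (2R,3R)-1-chloro-3,7-dimethyloct-6-ene-2,3-diol F1. K2CO3 in MeOH closes it to (2R)-6-methyl-2-[(2S)-oxiran-2-yl]hept-5-en-2-ol F2. The dipotassium salt of 4 (KOH, t-BuOH–H2O, 70 °C) opens F2 at its CH2 terminus and gives 10 directly. The route is rejoined at 10, which is closed to 11 with TsOH as before.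

The key alkylation of step 5 can fail through O-alkylation, double alkylation at C6, or base-induced loss of 8. If so, the polarity of both partners is inverted. This fallback sets out from 4 and 8 and comes back at 9. PhI(OAc)2/KOH in MeOH converts 4 into its phenyliodonium ylide F3, which makes the ring carbon the electrophile. Zn/TMSCl/Et3N in THF converts 8 into (3R)-3,7-dimethyl-2,3-bis(trimethylsilyloxy)octa-1,6-diene F4. Cu(acac)2 (5 mol %) in CH2Cl2 couples F3 with F4 through the copper carbenoid, which attacks the enol ether far faster than the trisubstituted alkene. This gives the cyclic silyl ketal 6-hydroxy-5,5-dimethyl-2-[(2R)-6-methyl-2-(trimethylsilyloxy)hept-5-en-2-yl]-7-(2-methylpropanoyl)-2-(trimethylsilyloxy)-2,3-dihydro-1-benzofuran-4(5H)-one F5. KF/citric acid in aqueous THF hydrolyses F5 (either ring-closure regioisomer) to 9.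

The one-flask oxidative opening of step 4 may suffer from the neighbouring tertiary hydroxyl, for example by methylthiomethyl ether formation or rearrangement of the activated epoxide. If so, opening and oxidation are separated. This fallback sets out from 6 and comes back at 9. MgBr2·OEt2 (Et2O, −20 °C) opens 6 at the CH2 terminus to (3R)-1-bromo-3,7-dimethyloct-6-ene-2,3-diol F6. Dess–Martin periodinane/NaHCO3 (CH2Cl2, 0 °C) oxidises the secondary alcohol to (3R)-1-bromo-3-hydroxy-3,7-dimethyloct-6-en-2-one F7. F7 then takes the place of 8 under the conditions of step 5 and gives 9.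

**Further compounds**
F1 | step 6 | (2R,3R)-1-chloro-3,7-dimethyloct-6-ene-2,3-diol | CC(C)=CCC[C@@](C)(O)[C@@H](O)CCl
F2 | step 6 | (2R)-6-methyl-2-[(2S)-oxiran-2-yl]hept-5-en-2-ol | CC(C)=CCC[C@@](C)(O)[C@@H]1CO1
F3 | step 5 | phenyliodonium ylide of 4 (ylide carbon C6) | CC(C)C(=O)C1=C(O)C(C)(C)C(=O)[C-]([I+]c2ccccc2)C1=O
F4 | step 5 | (3R)-3,7-dimethyl-2,3-bis(trimethylsilyloxy)octa-1,6-diene | CC(C)=CCC[C@@](C)(O[Si](C)(C)C)C(=C)O[Si](C)(C)C
F5 | step 5 | 6-hydroxy-5,5-dimethyl-2-[(2R)-6-methyl-2-(trimethylsilyloxy)hept-5-en-2-yl]-7-(2-methylpropanoyl)-2-(trimethylsilyloxy)-2,3-dihydro-1-benzofuran-4(5H)-one, both ketal epimers | CC(C)=CCC[C@@](C)(O[Si](C)(C)C)C1(O[Si](C)(C)C)CC2=C(O1)C(C(=O)C(C)C)=C(O)C(C)(C)C2=O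
F6 | step 4 | (3R)-1-bromo-3,7-dimethyloct-6-ene-2,3-diol, both C2 epimers | CC(C)=CCC[C@@](C)(O)C(O)CBr
F7 | step 4 | (3R)-1-bromo-3-hydroxy-3,7-dimethyloct-6-en-2-one | CC(C)=CCC[C@@](C)(O)C(=O)CBr
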